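Retrosynthesis: the C5 O–methyl bond is cut last; ring A is then cut at C4a–C5 and C8–C8a, because C5–C8 with oxygen on C5 and C7 correspond to a 1,1,3-trioxygenated butadiene, and the C4a=C8a bond shared with the pyranone ring corresponds to the C5=C6 bond of a monocyclic 4-pyranone made dienophilic by a nitro group on C5.
The nitropyranone is cut at O1–C6 and C5–C6 (one carbon from a formamide acetal), at C4–C5 (acylation of nitromethane) and at C2–C3 (Meldrum's acid), leading back to hexacosanoic acid, which supplies the C25 chain and C2.
Forward: the chain is extended to a ketal-masked β-keto acid, nitromethane is acylated, and aminomethylenation followed by acid closure gives the pyranone ring first; ring A is then annulated by Diels–Alder reaction with loss of HNO2 and MeOH, and the C5 phenol is freed.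
Stereochemistry: the target has no stereocentre; the two centres of the transient cycloadduct (C4a, C8a) are set cis by suprafacial addition and disappear on aromatisation.

Key step: step 9

Assumption: the pentacosyl chain is unbranched as drawn; the long chain makes all intermediates waxy and poorly soluble in polar media, so THF or toluene is used as (co)solvent and reactions are run warm where needed. Bicyclic compounds carry chromone numbering (O1, C2–C4, C4a, C5–C8, C8a), monocyclic ones pyranone numbering (O1, C2–C6).

Step 1
Reactants: 1 hexacosanoic acid; 2 Meldrum's acid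
Product: 4 methyl 3-oxooctacosanoate, via acyl Meldrum's acid 3 (not isolated)
Conditions: DCC, DMAP, CH2Cl2/THF, 0 °C to rt; filter, wash with 1 M HCl; then MeOH/toluene, reflux
Reagents that add atoms: methanol, CO
Why: Carbodiimide-mediated C-acylation of Meldrum's acid followed by alcoholysis with loss of acetone and CO2 is the standard two-carbon homologation of a carboxylic acid to a β-keto ester.

Step 2
Reactants: 4 methyl 3-oxooctacosanoate
Product: 5 methyl 2-(2-pentacosyl-1,3-dioxolan-2-yl)acetate
Conditions: HOCH2CH2OH, pTsOH·H2O (cat.), toluene, Dean–Stark, reflux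
Reagents that add atoms: ethylene glycol, OCCO
Why: Acid-catalysed ketalisation with azeotropic removal of water masks the ketone of a β-keto ester as a dioxolane, so that the later acylation is not disturbed by a 1,3-dicarbonyl methylene; any glycol ester formed by transesterification should converge on the same acid in step 3.

Step 3
Reactants: 5 methyl 2-(2-pentacosyl-1,3-dioxolan-2-yl)acetate
Product: 6 2-(2-pentacosyl-1,3-dioxolan-2-yl)acetic acid
Conditions: LiOH·H2O, THF/MeOH/H2O, 50 °C; then 1 M HCl to pH 4, 0 °C
Reagents that add atoms: lithium hydroxide, [Li+].[OH-]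
Why: Ester saponification leaves the base-stable dioxolane untouched, and brief cold acidification should free the acid without hydrolysing the ketal.

Step 4
Reactants: 6 2-(2-pentacosyl-1,3-dioxolan-2-yl)acetic acid; 7 nitromethane
Product: 9 1-nitro-3-(2-pentacosyl-1,3-dioxolan-2-yl)propan-2-one, via acyl imidazolide 8 (not isolated)
Conditions: CDI, THF, 40 °C; then CH3NO2 (5 equiv), KOtBu (2.2 equiv), THF/DMSO, rt; AcOH work-up
Reagents that add atoms: none
Why: Claisen-type C-acylation of potassium nitronate by an acyl imidazolide is the established route to α-nitro ketones, the product being held in the flask as its nitronate salt, which shields it from further acylation and from cleavage.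

Step 5
Reactants: 9 1-nitro-3-(2-pentacosyl-1,3-dioxolan-2-yl)propan-2-one
Product: 10 4-(dimethylamino)-3-nitro-1-(2-pentacosyl-1,3-dioxolan-2-yl)but-3-en-2-one
Conditions: Me2NCH(OMe)2 (1.5 equiv), toluene, 60 °C
Reagents that add atoms: N,N-dimethylformamide dimethyl acetal, COC(OC)N(C)C
Why: Aminomethylenation with a formamide acetal takes place at the only doubly activated methylene (between C=O and NO2), a condensation well known for α-nitro ketones, while the other CH2 is flanked by a single carbonyl and the masked ketone and should stay inert.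

Step 6
Reactants: 10 4-(dimethylamino)-3-nitro-1-(2-pentacosyl-1,3-dioxolan-2-yl)but-3-en-2-one
Product: 12 5-nitro-2-pentacosyl-4H-pyran-4-one, via aminomethylene nitro diketone 11 (not isolated)
Conditions: 2 M aq. HCl, THF, 50 °C
Reagents that add atoms: water, O
Why: Acid hydrolysis of the dioxolane releases the 1,3-diketone, whose enol oxygen adds to the protonated enaminone carbon in a 6-endo-trig addition–elimination with loss of dimethylamine, the usual enaminone cyclisation to 4-pyranones and chromones.

Step 7
Reactants: 13 1,1-dimethoxyethene; 14 acetyl chloride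
Product: 15 4,4-dimethoxybut-3-en-2-one
Conditions: Et3N, Et2O, 0 °C to rt (slow addition of 14)
Reagents that add atoms: none
Why: C-acylation of the nucleophilic ketene acetal by the acid chloride, followed by amine-mediated proton loss from the dialkoxycarbenium intermediate, is the classical preparation of acyl ketene acetals.

Step 8
Reactants: 15 4,4-dimethoxybut-3-en-2-one
Product: 16 1,1-dimethoxy-3-(trimethylsilyloxy)buta-1,3-diene
Conditions: LiN(iPr)2 (commercial solution), THF, −78 °C; Me3SiCl, −78 °C to rt; distil, use fresh
Reagents that add atoms: chlorotrimethylsilane, C[Si](C)(C)Cl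
Why: Kinetic deprotonation of the methyl ketone and O-silylation of the enolate (silyl enol ether formation) give the 2-silyloxydiene, as in the preparation of 1-alkoxy-3-silyloxybutadienes from β-alkoxy enones.

Step 9
Reactants: 12 5-nitro-2-pentacosyl-4H-pyran-4-one; 16 1,1-dimethoxy-3-(trimethylsilyloxy)buta-1,3-diene
Product: 20 7-hydroxy-5-methoxy-2-pentacosyl-4H-chromen-4-one, via cis-fused nitro cycloadduct 17 (not isolated), via 5,8-dihydrochromenone dimethyl ketal 18 (not isolated), via 7-trimethylsilyl ether 19 (not isolated)
Conditions: 16 (3 equiv), toluene, sealed tube, 110 °C; then 1 M HCl, THF, rt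
Reagents that add atoms: none
Why: Proposed new method: the CH2 terminus of diene 16, its most nucleophilic carbon, should add to pyranone C6, which is β to both the nitro group and the C4 carbonyl, and the nitronate carbon (pyranone C5) then collapses onto the dimethoxycarbenium carbon, so that C8–C8a and C4a–C5 form in an asynchronous polar [4+2] cycloaddition to give 17. The closest known reaction type is the polar Diels–Alder reaction of 3-nitrocoumarins and other nitro-substituted benzo-fused and heteroaromatic dienophiles with 1-alkoxy-3-silyloxybutadienes, which likewise ends in loss of nitrous acid and aromatisation; a monocyclic 3-nitro-4-pyranone has not been shown in this role. Ring A closes as a six-membered carbocycle in an intermolecular [4+2] mode, the second bond arising by 6-exo-trig attack of the nitronate carbon on the oxocarbenium carbon. The only stereocentres, C4a and C8a of 17, are transient: suprafacial addition places the nitro group and the C8a hydrogen syn, as thermal syn-elimination of HNO2 to 18 requires, after which 1,4-loss of methanol from the C5 ketal (the C8 hydrogens being vinylogously acidic through C8a=C4a–C4=O) aromatises to 19 and the acidic work-up cleaves the silyl ether. The step needs regioselectivity (oxygen at C5 and C7, not C6 and C8) and site selectivity for C5=C6 over C2=C3, and both rest on the nitro group, which makes C6 the single most electrophilic carbon while C2=C3 is only an alkyl-substituted vinylogous ester. Neutral, non-nucleophilic thermal conditions are chosen so that ring closure can outrun retro-oxa-Michael opening of the pyranone at the nitronate stage.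

Step 10
Reactants: 20 7-hydroxy-5-methoxy-2-pentacosyl-4H-chromen-4-one
Product: 21 5,7-dihydroxy-2-pentacosyl-4H-chromen-4-one
Conditions: BCl3 (1 M in CH2Cl2, 3 equiv), CH2Cl2, 0 °C to rt; then H2O
Reagents that add atoms: none
Why: BCl3 binds the C4 carbonyl and the peri C5 methoxy oxygen, so chloride cleaves that O–CH3 bond (chelation-assisted Lewis acid demethylation, standard for 5-methoxychromones and flavones), and aqueous work-up should release both phenols.

Compound list
1 | hexacosanoic acid | CCCCCCCCCCCCCCCCCCCCCCCCCC(=O)O | starting material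
2 | Meldrum's acid (2,2-dimethyl-1,3-dioxane-4,6-dione) | CC1(C)OC(=O)CC(=O)O1 | starting material
3 | 5-(1-hydroxyhexacosylidene)-2,2-dimethyl-1,3-dioxane-4,6-dione (acyl Meldrum's acid, enol form; not isolated) | CCCCCCCCCCCCCCCCCCCCCCCCCC(O)=C1C(=O)OC(C)(C)OC1=O | intermediate
4 | methyl 3-oxooctacosanoate | CCCCCCCCCCCCCCCCCCCCCCCCCC(=O)CC(=O)OC | intermediate
5 | methyl 2-(2-pentacosyl-1,3-dioxolan-2-yl)acetate | CCCCCCCCCCCCCCCCCCCCCCCCCC1(CC(=O)OC)OCCO1 | intermediate
6 | 2-(2-pentacosyl-1,3-dioxolan-2-yl)acetic acid | CCCCCCCCCCCCCCCCCCCCCCCCCC1(CC(=O)O)OCCO1 | intermediate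
7 | nitromethane | C[N+](=O)[O-] | starting material
8 | 1-(imidazol-1-yl)-2-(2-pentacosyl-1,3-dioxolan-2-yl)ethan-1-one (acyl imidazolide; not isolated) | CCCCCCCCCCCCCCCCCCCCCCCCCC1(CC(=O)n2ccnc2)OCCO1 | intermediate
9 | 1-nitro-3-(2-pentacosyl-1,3-dioxolan-2-yl)propan-2-one | CCCCCCCCCCCCCCCCCCCCCCCCCC1(CC(=O)C[N+](=O)[O-])OCCO1 | intermediate
10 | 4-(dimethylamino)-3-nitro-1-(2-pentacosyl-1,3-dioxolan-2-yl)but-3-en-2-one (push–pull alkene, geometry not fixed) | CCCCCCCCCCCCCCCCCCCCCCCCCC1(CC(=O)C(=CN(C)C)[N+](=O)[O-])OCCO1 | intermediate
11 | 1-(dimethylamino)-2-nitrotriacont-1-ene-3,5-dione (not isolated) | CCCCCCCCCCCCCCCCCCCCCCCCCC(=O)CC(=O)C(=CN(C)C)[N+](=O)[O-] | intermediate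
12 | 5-nitro-2-pentacosyl-4H-pyran-4-one | CCCCCCCCCCCCCCCCCCCCCCCCCc1cc(=O)c([N+](=O)[O-])co1 | intermediate
13 | 1,1-dimethoxyethene | C=C(OC)OC | starting material
14 | acetyl chloride | CC(=O)Cl | starting material
15 | 4,4-dimethoxybut-3-en-2-one | CC(=O)C=C(OC)OC | intermediate
16 | 1,1-dimethoxy-3-(trimethylsilyloxy)buta-1,3-diene | C=C(O[Si](C)(C)C)C=C(OC)OC | intermediate
17 | rac-cis-5,5-dimethoxy-4a-nitro-2-pentacosyl-7-(trimethylsilyloxy)-4a,5,8,8a-tetrahydro-4H-chromen-4-one (NO2 at C4a and H at C8a on the same face; racemic, one enantiomer drawn; not isolated) | CCCCCCCCCCCCCCCCCCCCCCCCCC1=CC(=O)[C@]2([N+](=O)[O-])C(OC)(OC)C=C(O[Si](C)(C)C)C[C@@H]2O1 | intermediate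
18 | 5,5-dimethoxy-2-pentacosyl-7-(trimethylsilyloxy)-5,8-dihydro-4H-chromen-4-one (not isolated) | CCCCCCCCCCCCCCCCCCCCCCCCCC1=CC(=O)C2=C(O1)CC(O[Si](C)(C)C)=CC2(OC)OC | intermediate
19 | 5-methoxy-2-pentacosyl-7-(trimethylsilyloxy)-4H-chromen-4-one (not isolated) | CCCCCCCCCCCCCCCCCCCCCCCCCc1cc(=O)c2c(OC)cc(O[Si](C)(C)C)cc2o1 | intermediate
20 | 7-hydroxy-5-methoxy-2-pentacosyl-4H-chromen-4-one | CCCCCCCCCCCCCCCCCCCCCCCCCc1cc(=O)c2c(OC)cc(O)cc2o1 | intermediate
21 | 5,7-dihydroxy-2-pentacosyl-4H-chromen-4-one | CCCCCCCCCCCCCCCCCCCCCCCCCc1cc(=O)c2c(O)cc(O)cc2o1 | target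

Total step count: 10. Longest linear sequence: 8 steps (steps 1–6, 9, 10); the diene branch (steps 7–8) joins at step 9.

Steps most likely to fail

Step 9 (the proposed new method). After the first C–C bond has formed, the nitronate may expel the ring oxygen (retro-oxa-Michael opening of the pyranone) instead of closing ring A. The liberated nitrous acid may also consume the diene or nitrosate the electron-rich product, and elimination of HNO2 from the adduct may stall. The fallback uses known chemistry, sets out from 1 and comes back to the route at 21. Acid 1 is converted with oxalyl chloride and catalytic DMF into hexacosanoyl chloride F1. This acylates the phenol of commercial 2-hydroxy-4,6-dimethoxyacetophenone (Et3N, DMAP, CH2Cl2) to give 2-acetyl-3,5-dimethoxyphenyl hexacosanoate F2. Baker–Venkataraman rearrangement (KOtBu, THF) then gives 1-(2-hydroxy-4,6-dimethoxyphenyl)octacosane-1,3-dione F3. Acid cyclodehydration (H2SO4, AcOH) closes the pyranone ring onto the preformed arene to give 5,7-dimethoxy-2-pentacosyl-4H-chromen-4-one F4, and BBr3 in CH2Cl2 removes both methyl groups to give 21.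

Step 4. The long-chain imidazolide may be poorly soluble in the polar medium needed for the nitronate, base may open the dioxolane by β-elimination, or the nitronate may be acylated twice. The fallback forms the same C–C bond by addition rather than acylation; it sets out from 5 and returns at 9. Ester 5 is reduced with iBu2AlH (toluene/CH2Cl2, −78 °C) to 2-(2-pentacosyl-1,3-dioxolan-2-yl)acetaldehyde F5. A Henry reaction with nitromethane 7 (catalytic KOtBu, THF/tBuOH) gives racemic 1-nitro-3-(2-pentacosyl-1,3-dioxolan-2-yl)propan-2-ol F6. Oxidation of the nitro alcohol with Dess–Martin periodinane (NaHCO3-buffered CH2Cl2) gives 9.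

Step 6. In aqueous acid the aminomethylene carbon may be lost by hydrolysis, or the nitro diketone may undergo retro-Claisen cleavage before the ring closes. The fallback separates unmasking from ring closure and brings in C6 under anhydrous acylating conditions; it sets out from 9 and returns at 12. The dioxolane of 9 is removed first (pTsOH, acetone/H2O, 50 °C) to give 1-nitrononacosane-2,4-dione F7. This is treated with acetic formic anhydride and HCOONa, the reagent pair used to turn 2-hydroxy-ω-nitroacetophenones into 3-nitrochromones. The weak base ionises only the nitro-activated methylene, so the formyl carbon is delivered there and the diketone enol closes onto it with loss of water to give 12.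

Further compounds
F1 | step 9 | hexacosanoyl chloride | CCCCCCCCCCCCCCCCCCCCCCCCCC(=O)Cl
F2 | step 9 | 2-acetyl-3,5-dimethoxyphenyl hexacosanoate | CCCCCCCCCCCCCCCCCCCCCCCCCC(=O)Oc1cc(OC)cc(OC)c1C(C)=O
F3 | step 9 | 1-(2-hydroxy-4,6-dimethoxyphenyl)octacosane-1,3-dione | CCCCCCCCCCCCCCCCCCCCCCCCCC(=O)CC(=O)c1c(O)cc(OC)cc1OC
F4 | step 9 | 5,7-dimethoxy-2-pentacosyl-4H-chromen-4-one | CCCCCCCCCCCCCCCCCCCCCCCCCc1cc(=O)c2c(OC)cc(OC)cc2o1
F5 | step 4 | 2-(2-pentacosyl-1,3-dioxolan-2-yl)acetaldehyde | CCCCCCCCCCCCCCCCCCCCCCCCCC1(CC=O)OCCO1
F6 | step 4 | 1-nitro-3-(2-pentacosyl-1,3-dioxolan-2-yl)propan-2-ol (racemic) | CCCCCCCCCCCCCCCCCCCCCCCCCC1(CC(O)C[N+](=O)[O-])OCCO1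
F7 | step 6 | 1-nitrononacosane-2,4-dione | CCCCCCCCCCCCCCCCCCCCCCCCCC(=O)CC(=O)C[N+](=O)[O-]
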